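**Retrosynthetic overview**
1. The route rests on the cis-fused γ-lactone (O–C6, C7–C11, C12=O) on the C6–C7 bond of the seven-membered carbocycle. It is the one-oxygen ring expansion of a cyclobutanone fused to that bond, so C6–C12 and C7–C11 are cut back to dichloroketene plus the C6=C7 bond of a cyclohept-6-ene.
2. The cycloheptene is closed at C5–C6 by an intramolecular Nozaki–Hiyama–Kishi addition of a (Z)-alkenyl iodide to an α-alkoxy aldehyde.
3. C1 comes from Sharpless epoxidation of a 2-substituted allylic alcohol followed by titanium-mediated pivalate opening; C9/C10 come from a Brown (Z)-crotylboration of (Z)-4-iodobut-3-enal.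
4. Ring order: seven-membered carbocycle (step 15), four-membered ketone (step 17), five-membered lactone (step 19), then the C11=C13 methylene.
5. Last: C5 isovalerate, C2 aldehyde, (E)-propenyl addition, oxidation to the enone, removal of the C9 silyl ether.

Key step: step 17

Remark: atoms are numbered C1 (carbinol carbon bearing C2 and the oxygen O1), C5 (CH–O-isovalerate), C6 (lactone CH–O), C7 (ring-fusion CH bearing C11; C12 lactone carbonyl, C13 methylene), C8 (CH2), C9 (CHOH), C10 (CH–CH3); β is the ring face of the C5 and C9 oxygens, α the face of O1, the C6 oxygen, C11 and the C10 methyl; C5 is carried as a triethylsilyl ether and C9 as a tert-butyldimethylsilyl (TBS) ether so that C5 alone can be unmasked for acylation.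

Step 1
Reactants: 1 but-3-yn-1-ol
Product: 2 4-iodobut-3-yn-1-ol
Conditions: N-iodosuccinimide, AgNO3 (10 mol%), acetone, rt, dark
Reagents that add atoms: N-iodosuccinimide, O=C1CCC(=O)N1I
Why: Silver-catalysed electrophilic iodination of the terminal alkyne C–H gives the 1-iodoalkyne and leaves the primary alcohol untouched.

Step 2
Reactants: 2 4-iodobut-3-yn-1-ol
Product: 3 (Z)-4-iodobut-3-en-1-ol
Conditions: 2-nitrobenzenesulfonylhydrazide, Et3N, THF/i-PrOH, rt
Reagents that add atoms: none
Why: Diimide reduction: diimide released from the sulfonylhydrazide transfers two hydrogens to one face of the iodoalkyne in a concerted syn step, which should give the (Z)-iodoalkene without cleaving the C–I bond.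

Step 3
Reactants: 3 (Z)-4-iodobut-3-en-1-ol
Product: 4 (Z)-4-iodobut-3-enal
Conditions: Dess–Martin periodinane, CH2Cl2, 0 °C to rt; used at once
Reagents that add atoms: none
Why: Dess–Martin oxidation under base-free conditions should give the β,γ-unsaturated aldehyde without moving the double bond into conjugation.

Step 4
Reactants: 4 (Z)-4-iodobut-3-enal; 5 cis-but-2-ene
Product: 9 (1Z,4R,5R)-1-iodo-5-methylhepta-1,6-dien-4-ol, via (Z)-but-2-enylpotassium 6 (not isolated), via (Z)-crotyl-bis(isopinocampheyl)borane 7 (not isolated), via borinate ester 8 (not isolated)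
Conditions: n-BuLi, KOt-Bu, THF, −78 to −45 °C; (−)-Ipc2BOMe, −78 °C; BF3·OEt2; then 4, −78 °C; NaOH, H2O2, 0 °C to rt
Reagents that add atoms: none
Why: Brown asymmetric crotylboration: the (Z)-crotylborane adds through a closed chair (Zimmerman–Traxler) transition state, so the Z geometry gives the syn C9/C10 pair, and the isopinocampheyl groups derived from (+)-α-pinene direct attack to the Si face of the aldehyde, setting (4R,5R).

Step 5
Reactants: 9 (1Z,4R,5R)-1-iodo-5-methylhepta-1,6-dien-4-ol
Product: 10 TBS ether of 9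
Conditions: TBSOTf, 2,6-lutidine, CH2Cl2, −78 to 0 °C
Reagents that add atoms: tert-butyldimethylsilyl triflate, CC(C)(C)[Si](C)(C)OS(=O)(=O)C(F)(F)F
Why: Silylation of the secondary alcohol with a silyl triflate and a hindered base gives the C9 TBS ether that is meant to stay until the last step.

Step 6
Reactants: 10 TBS ether of 9
Product: 12 (3R,4R,6Z)-4-[(tert-butyldimethylsilyl)oxy]-7-iodo-3-methylhept-6-en-1-ol, via B-alkyl-9-borabicyclononane 11 (not isolated)
Conditions: 9-BBN, THF, 0 °C to rt; then NaOH, H2O2, 0 °C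
Reagents that add atoms: hydrogen peroxide, OO
Why: Hydroboration–oxidation: the bulky borane adds boron only to the terminal carbon of the monosubstituted alkene, the (Z)-iodoalkene being deactivated, and alkaline peroxide replaces boron by hydroxyl with no change at C9 or C10.

Step 7
Reactants: 12 primary alcohol
Product: 13 (3R,4R,6Z)-4-[(tert-butyldimethylsilyl)oxy]-7-iodo-3-methylhept-6-enal
Conditions: Dess–Martin periodinane, CH2Cl2, 0 °C to rt
Reagents that add atoms: none
Why: Dess–Martin oxidation of the primary alcohol gives the aldehyde, whose stereocentre C10 is β to the carbonyl and cannot epimerise.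

Step 8
Reactants: 13 aldehyde
Product: 14 (3R,4R,6Z)-4-[(tert-butyldimethylsilyl)oxy]-7-iodo-3-methyl-2-methylidenehept-6-enal
Conditions: aq. CH2O (37%), pyrrolidine (10 mol%), propionic acid (10 mol%), i-PrOH, 45 °C
Reagents that add atoms: formaldehyde, C=O
Why: Amine-catalysed α-methylenation (Mannich condensation of the enamine with formaldehyde, then loss of the amine) puts the future C5 carbon on C1 and gives the 2-substituted acrolein.

Step 9
Reactants: 14 enal
Product: 15 (3R,4R,6Z)-4-[(tert-butyldimethylsilyl)oxy]-7-iodo-3-methyl-2-methylidenehept-6-en-1-ol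
Conditions: NaBH4, CeCl3·7H2O, MeOH, 0 °C
Reagents that add atoms: none
Why: Luche 1,2-reduction of the enal gives the 2-substituted allylic alcohol needed for the directed epoxidation.

Step 10
Reactants: 15 allylic alcohol
Product: 16 {(2R)-2-[(2S,3R,5Z)-3-[(tert-butyldimethylsilyl)oxy]-6-iodohex-5-en-2-yl]oxiran-2-yl}methanol
Conditions: t-BuOOH, Ti(OiPr)4 (10 mol%), D-(−)-diethyl tartrate (12 mol%), 4 Å molecular sieves, CH2Cl2, −20 °C
Reagents that add atoms: tert-butyl hydroperoxide, CC(C)(C)OO
Why: Sharpless asymmetric epoxidation: the titanium tartrate binds the allylic alcohol and delivers oxygen to one alkene face under reagent control, D-(−)-tartrate giving the (R)-2-substituted glycidol that places O1 correctly on C1, while the isolated iodoalkene does not react.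

Step 11
Reactants: 16 epoxy alcohol
Product: 17 (2R,3S,4R,6Z)-4-[(tert-butyldimethylsilyl)oxy]-2-hydroxy-2-(hydroxymethyl)-7-iodo-3-methylhept-6-en-1-yl 2,2-dimethylpropanoate
Conditions: pivalic acid, Ti(OiPr)4 (1.5 equiv), CH2Cl2, rt
Reagents that add atoms: pivalic acid, CC(C)(C)C(=O)O
Why: Titanium-mediated opening of a 2,3-epoxy alcohol: pivalate attacks the distal, unhindered epoxide CH2 (C5) of the titanium-bound substrate, so the C1–O bond is never broken and the C1 configuration is kept.

Step 12
Reactants: 17 diol pivalate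
Product: 18 {(4R)-4-[(2S,3R,5Z)-3-[(tert-butyldimethylsilyl)oxy]-6-iodohex-5-en-2-yl]-2,2-dimethyl-1,3-dioxolan-4-yl}methyl 2,2-dimethylpropanoate
Conditions: 2,2-dimethoxypropane, pyridinium p-toluenesulfonate (cat.), CH2Cl2, rt
Reagents that add atoms: 2,2-dimethoxypropane, COC(C)(C)OC
Why: Acid-catalysed transketalisation closes the five-membered acetonide over the only 1,2-diol (tertiary C1–OH, primary C2–OH), which fixes the roles of the two CH2–O arms on C1.

Step 13
Reactants: 18 acetonide pivalate
Product: 19 {(4S)-4-[(2S,3R,5Z)-3-[(tert-butyldimethylsilyl)oxy]-6-iodohex-5-en-2-yl]-2,2-dimethyl-1,3-dioxolan-4-yl}methanol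
Conditions: i-Bu2AlH, CH2Cl2, −78 °C; aq. potassium sodium tartrate
Reagents that add atoms: none
Why: Reductive ester cleavage with i-Bu2AlH at low temperature frees the C5 alcohol without touching the acetonide, the silyl ether or the iodoalkene.

Step 14
Reactants: 19 alcohol
Product: 20 (4R)-4-[(2S,3R,5Z)-3-[(tert-butyldimethylsilyl)oxy]-6-iodohex-5-en-2-yl]-2,2-dimethyl-1,3-dioxolane-4-carbaldehyde
Conditions: Dess–Martin periodinane, CH2Cl2, 0 °C to rt
Reagents that add atoms: none
Why: Dess–Martin oxidation gives the α-alkoxy aldehyde, which has no α-hydrogen and so cannot epimerise.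

Step 15
Reactants: 20 aldehyde
Product: 21 cyclohept-6-en-5β-ol with C1/C2 acetonide (O1 α, C2 β), 10α-methyl and 9β-OTBS
Conditions: CrCl2 (8 equiv), NiCl2 (2 mol%), DMSO (0.005 M), rt
Reagents that add atoms: none
Why: Intramolecular Nozaki–Hiyama–Kishi reaction: zerovalent nickel inserts into the C6–I bond, the alkenyl group passes to trivalent chromium with retention of the Z geometry and adds to the C5 aldehyde to close the seven-membered ring, and the 5β-OH (trans to O1) is expected from a chair-like transition state with the C10 methyl and C9 silyloxy groups equatorial in which the C5=O dipole lies anti to the C1–O1 bond, chromium not chelating in DMSO.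

Step 16
Reactants: 21 cycloheptenol
Product: 22 5β-triethylsilyl ether of 21 (key precursor)
Conditions: Et3SiOTf, 2,6-lutidine, CH2Cl2, −78 °C
Reagents that add atoms: triethylsilyl triflate, CC[Si](CC)(CC)OS(=O)(=O)C(F)(F)F
Why: Silylation of the hindered allylic alcohol with the reactive silyl triflate installs a group that shields the β face of C6 and can later be removed in the presence of the C9 TBS ether.

Step 17
Reactants: 22 5β-triethylsilyl ether; 23 trichloroacetyl chloride
Product: 25 cis-fused α,α-dichlorocyclobutanone on the C6–C7 bond, via dichloroketene 24 (not isolated)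
Conditions: 23 (slow addition), Zn–Cu couple, Et2O/DME (5:1), rt
Reagents that add atoms: none
Why: Zinc reduces trichloroacetyl chloride to dichloroketene 24, which adds to the cis C6=C7 bond of 22 in a concerted but asynchronous [2+2] step in which the ketene carbonyl carbon C12 bonds first, to C6, and the CCl2 carbon C11 then closes on C7. The closest known reaction type is the dichloroketene–cycloalkene cycloaddition used to make ring-fused cyclobutanones as precursors of γ-lactones. The four-membered ring (C6, C7, C11, C12) is closed suprafacially on the alkene, so its fusion to the seven-membered ring is necessarily cis and the stereocentres C6 and C7 are set together. Their sense is fixed by the C5 centre: the pseudoaxial C5–OSiEt3 group covers the β face of C6, so the ketene should add from the α face and place C12, the site of the future lactone oxygen, trans to the C5 oxygen. The step needs regioselectivity (C12 on C6) and α-facial selectivity; the first rests on the inductive pull of the C5 oxygen, which disfavours positive charge at C6 and leaves the less hindered C7 to take the bulkier CCl2 end, the second on the allylic silyl ether. Dimethoxyethane ties up ZnCl2 so that the acetonide and both silyl ethers should survive.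

Step 18
Reactants: 25 dichlorocyclobutanone
Product: 26 cis-fused cyclobutanone (C11 = CH2)
Conditions: Zn dust, NH4Cl, MeOH, rt
Reagents that add atoms: none
Why: Zinc reduces both C–Cl bonds α to the strained ketone (reductive dehalogenation through the zinc enolate) under weakly acidic conditions that the silyl ethers and the acetonide should tolerate.

Step 19
Reactants: 26 cyclobutanone
Product: 27 cis-fused γ-lactone (O–C6 α, C11–C7 α)
Conditions: m-chloroperbenzoic acid, NaHCO3, CH2Cl2, 0 °C to rt
Reagents that add atoms: m-chloroperbenzoic acid, O=C(OO)c1cccc(Cl)c1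
Why: Baeyer–Villiger oxidation driven by relief of cyclobutanone strain: the more substituted carbon C6 migrates to oxygen with retention, giving the lactone with its ring oxygen on C6.

Step 20
Reactants: 27 γ-lactone
Product: 30 α-methylene lactone (C11=C13), via Mannich base 28 (not isolated), via trimethylammonium iodide 29 (not isolated)
Conditions: LiN(i-Pr)2, THF, −78 °C; CH2=NMe2+ I−, −78 °C to rt; MeI, rt; aq. NaHCO3, rt
Reagents that add atoms: N,N-dimethylmethyleneiminium iodide (Eschenmoser's salt), C=[N+](C)C.[I-]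
Why: Lactone α-methylenation by the Mannich route: the lithium enolate at C11 is aminomethylated, the amine is quaternised and trimethylamine is eliminated under mild base to give the exocyclic alkene, no other enolisable carbonyl being present at this stage.

Step 21
Reactants: 30 α-methylene lactone
Product: 31 5β-alcohol
Conditions: HF·pyridine, pyridine, THF, 0 °C
Reagents that add atoms: none
Why: Buffered fluoride desilylation cleaves the triethylsilyl ether much faster than the TBS ether and leaves the acetonide in place.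

Step 22
Reactants: 31 5β-alcohol; 32 3-methylbutanoic anhydride
Product: 33 5β-isovalerate
Conditions: 4-(dimethylamino)pyridine, Et3N, CH2Cl2, rt
Reagents that add atoms: none
Why: Nucleophile-catalysed acylation of the only free hydroxyl installs the isovalerate at C5.

Step 23
Reactants: 33 5β-isovalerate
Product: 34 C1,C2-diol
Conditions: AcOH/H2O (4:1), 40 °C
Reagents that add atoms: none
Why: Mild acid hydrolysis of the acetonide frees the tertiary C1–OH and primary C2–OH, while the hindered secondary TBS ether, the ester and the lactone should persist.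

Step 24
Reactants: 34 diol
Product: 35 C2 aldehyde (1α-hydroxy)
Conditions: 2,2,6,6-tetramethylpiperidin-1-oxyl (20 mol%), PhI(OAc)2, CH2Cl2, rt
Reagents that add atoms: none
Why: Oxoammonium-catalysed oxidation with PhI(OAc)2 as terminal oxidant converts the primary C2 alcohol into the aldehyde under neutral conditions, the tertiary C1–OH being inert.

Step 25
Reactants: 35 C2 aldehyde; 36 (E)-1-bromoprop-1-ene
Product: 37 C2 allylic alcohol bearing the (E)-propenyl group (C2 epimers)
Conditions: CrCl2, NiCl2 (1 mol%), DMF, rt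
Reagents that add atoms: none
Why: Nozaki–Hiyama–Kishi coupling: the alkenylchromium species formed from the (E)-bromide with retention of geometry adds only to the aldehyde and not to the lactone, the ester or the α-methylene lactone, since organochromium reagents are poor conjugate donors; the new C2 centre is removed in the next step.

Step 26
Reactants: 37 allylic alcohol
Product: 38 9-O-TBS ether of the target
Conditions: Dess–Martin periodinane, CH2Cl2, 0 °C to rt
Reagents that add atoms: none
Why: Dess–Martin oxidation of the secondary allylic alcohol gives the (E)-enone and erases the C2 stereocentre, the tertiary α-hydroxyl being inert.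

Step 27
Reactants: 38 9-O-TBS ether
Product: 39 target, (3aS,5R,6S,7S,8S,8aR)-7-[(2E)-but-2-enoyl]-5,7-dihydroxy-6-methyl-3-methylidene-2-oxooctahydro-2H-cyclohepta[b]furan-8-yl 3-methylbutanoate
Conditions: HF·pyridine, THF, 0 °C to rt
Reagents that add atoms: none
Why: Desilylation with HF·pyridine frees the C9 hydroxyl under acidic, non-nucleophilic conditions that spare the enone, the α-methylene lactone and the ester.

**Compound list**
1 | but-3-yn-1-ol | C#CCCO | starting material
2 | 4-iodobut-3-yn-1-ol | OCCC#CI | intermediate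
3 | (Z)-4-iodobut-3-en-1-ol | OCC/C=C\I | intermediate
4 | (Z)-4-iodobut-3-enal | O=CC/C=C\I | intermediate
5 | cis-but-2-ene | C/C=C\C | starting material
6 | (Z)-but-2-enylpotassium | C/C=C\C[K] | intermediate
7 | (Z)-crotyl-bis(isopinocampheyl)borane, isopinocampheyl groups from (+)-α-pinene | C/C=C\CB([C@@H]1C[C@@H]2C[C@H]([C@H]1C)C2(C)C)[C@@H]1C[C@@H]2C[C@H]([C@H]1C)C2(C)C | intermediate
8 | bis(isopinocampheyl)borinate ester of 9 | C=C[C@@H](C)[C@H](OB([C@@H]1C[C@@H]2C[C@H]([C@H]1C)C2(C)C)[C@@H]1C[C@@H]2C[C@H]([C@H]1C)C2(C)C)C/C=C\I | intermediate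
9 | (1Z,4R,5R)-1-iodo-5-methylhepta-1,6-dien-4-ol | C=C[C@@H](C)[C@H](O)C/C=C\I | intermediate
10 | tert-butyl{[(1Z,4R,5R)-1-iodo-5-methylhepta-1,6-dien-4-yl]oxy}dimethylsilane | C=C[C@@H](C)[C@H](O[Si](C)(C)C(C)(C)C)C/C=C\I | intermediate
11 | 9-[(3R,4R,6Z)-4-[(tert-butyldimethylsilyl)oxy]-7-iodo-3-methylhept-6-en-1-yl]-9-borabicyclo[3.3.1]nonane | C1CC2CCCC(C1)B2CC[C@@H](C)[C@H](O[Si](C)(C)C(C)(C)C)C/C=C\I | intermediate
12 | (3R,4R,6Z)-4-[(tert-butyldimethylsilyl)oxy]-7-iodo-3-methylhept-6-en-1-ol | OCC[C@@H](C)[C@H](O[Si](C)(C)C(C)(C)C)C/C=C\I | intermediate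
13 | (3R,4R,6Z)-4-[(tert-butyldimethylsilyl)oxy]-7-iodo-3-methylhept-6-enal | O=CC[C@@H](C)[C@H](O[Si](C)(C)C(C)(C)C)C/C=C\I | intermediate
14 | (3R,4R,6Z)-4-[(tert-butyldimethylsilyl)oxy]-7-iodo-3-methyl-2-methylidenehept-6-enal | C=C(C=O)[C@@H](C)[C@H](O[Si](C)(C)C(C)(C)C)C/C=C\I | intermediate
15 | (3R,4R,6Z)-4-[(tert-butyldimethylsilyl)oxy]-7-iodo-3-methyl-2-methylidenehept-6-en-1-ol | C=C(CO)[C@@H](C)[C@H](O[Si](C)(C)C(C)(C)C)C/C=C\I | intermediate
16 | {(2R)-2-[(2S,3R,5Z)-3-[(tert-butyldimethylsilyl)oxy]-6-iodohex-5-en-2-yl]oxiran-2-yl}methanol | OC[C@@]1(CO1)[C@@H](C)[C@H](O[Si](C)(C)C(C)(C)C)C/C=C\I | intermediate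
17 | (2R,3S,4R,6Z)-4-[(tert-butyldimethylsilyl)oxy]-2-hydroxy-2-(hydroxymethyl)-7-iodo-3-methylhept-6-en-1-yl 2,2-dimethylpropanoate | CC(C)(C)C(=O)OC[C@](O)(CO)[C@@H](C)[C@H](O[Si](C)(C)C(C)(C)C)C/C=C\I | intermediate
18 | {(4R)-4-[(2S,3R,5Z)-3-[(tert-butyldimethylsilyl)oxy]-6-iodohex-5-en-2-yl]-2,2-dimethyl-1,3-dioxolan-4-yl}methyl 2,2-dimethylpropanoate | CC(C)(C)C(=O)OC[C@]1(COC(C)(C)O1)[C@@H](C)[C@H](O[Si](C)(C)C(C)(C)C)C/C=C\I | intermediate
19 | {(4S)-4-[(2S,3R,5Z)-3-[(tert-butyldimethylsilyl)oxy]-6-iodohex-5-en-2-yl]-2,2-dimethyl-1,3-dioxolan-4-yl}methanol | OC[C@]1(COC(C)(C)O1)[C@@H](C)[C@H](O[Si](C)(C)C(C)(C)C)C/C=C\I | intermediate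
20 | (4R)-4-[(2S,3R,5Z)-3-[(tert-butyldimethylsilyl)oxy]-6-iodohex-5-en-2-yl]-2,2-dimethyl-1,3-dioxolane-4-carbaldehyde | O=C[C@]1(COC(C)(C)O1)[C@@H](C)[C@H](O[Si](C)(C)C(C)(C)C)C/C=C\I | intermediate
21 | cyclohept-6-en-5β-ol with C1/C2 acetonide (O1 α, C2 β), 10α-methyl, 9β-OTBS | C1C=C[C@H](O)[C@]2(COC(C)(C)O2)[C@@H](C)[C@@H]1O[Si](C)(C)C(C)(C)C | intermediate
22 | 5β-triethylsilyl ether of 21 (key precursor) | C1C=C[C@H](O[Si](CC)(CC)CC)[C@]2(COC(C)(C)O2)[C@@H](C)[C@@H]1O[Si](C)(C)C(C)(C)C | intermediate
23 | trichloroacetyl chloride | O=C(Cl)C(Cl)(Cl)Cl | starting material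
24 | dichloroketene | O=C=C(Cl)Cl | intermediate
25 | cis-fused α,α-dichlorocyclobutanone (C12=O on C6, CCl2 on C7, both α) | O=C1[C@H]2[C@H](O[Si](CC)(CC)CC)[C@]3(COC(C)(C)O3)[C@@H](C)[C@H](O[Si](C)(C)C(C)(C)C)C[C@H]2C1(Cl)Cl | intermediate
26 | cis-fused cyclobutanone (C11 = CH2) | O=C1[C@H]2[C@H](O[Si](CC)(CC)CC)[C@]3(COC(C)(C)O3)[C@@H](C)[C@H](O[Si](C)(C)C(C)(C)C)C[C@H]2C1 | intermediate
27 | cis-fused γ-lactone (O–C6 α, C11–C7 α), 5β-OSiEt3, 9β-OTBS, C1/C2 acetonide | O=C1O[C@H]2[C@H](O[Si](CC)(CC)CC)[C@]3(COC(C)(C)O3)[C@@H](C)[C@H](O[Si](C)(C)C(C)(C)C)C[C@H]2C1 | intermediate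
28 | 11-(dimethylaminomethyl) lactone (C11 epimers) | O=C1O[C@H]2[C@H](O[Si](CC)(CC)CC)[C@]3(COC(C)(C)O3)[C@@H](C)[C@H](O[Si](C)(C)C(C)(C)C)C[C@H]2C1CN(C)C | intermediate
29 | 11-(trimethylammoniomethyl) lactone iodide | O=C1O[C@H]2[C@H](O[Si](CC)(CC)CC)[C@]3(COC(C)(C)O3)[C@@H](C)[C@H](O[Si](C)(C)C(C)(C)C)C[C@H]2C1C[N+](C)(C)C.[I-] | intermediate
30 | α-methylene lactone (C11=C13), 5β-OSiEt3 | O=C1O[C@H]2[C@H](O[Si](CC)(CC)CC)[C@]3(COC(C)(C)O3)[C@@H](C)[C@H](O[Si](C)(C)C(C)(C)C)C[C@H]2C1=C | intermediate
31 | α-methylene lactone 5β-alcohol | O=C1O[C@H]2[C@H](O)[C@]3(COC(C)(C)O3)[C@@H](C)[C@H](O[Si](C)(C)C(C)(C)C)C[C@H]2C1=C | intermediate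
32 | 3-methylbutanoic anhydride | CC(C)CC(=O)OC(=O)CC(C)C | starting material
33 | 5β-isovalerate (C1/C2 acetonide, 9β-OTBS) | O=C1O[C@H]2[C@H](OC(=O)CC(C)C)[C@]3(COC(C)(C)O3)[C@@H](C)[C@H](O[Si](C)(C)C(C)(C)C)C[C@H]2C1=C | intermediate
34 | C1,C2-diol (1α-OH, 1β-CH2OH) | O=C1O[C@H]2[C@H](OC(=O)CC(C)C)[C@](O)(CO)[C@@H](C)[C@H](O[Si](C)(C)C(C)(C)C)C[C@H]2C1=C | intermediate
35 | C2 aldehyde (1α-OH, 1β-CHO) | O=C1O[C@H]2[C@H](OC(=O)CC(C)C)[C@](O)(C=O)[C@@H](C)[C@H](O[Si](C)(C)C(C)(C)C)C[C@H]2C1=C | intermediate
36 | (E)-1-bromoprop-1-ene | C/C=C/Br | starting material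
37 | C2 allylic alcohol with (E)-propenyl group (C2 epimers) | O=C1O[C@H]2[C@H](OC(=O)CC(C)C)[C@](O)(C(O)/C=C/C)[C@@H](C)[C@H](O[Si](C)(C)C(C)(C)C)C[C@H]2C1=C | intermediate
38 | 9-O-TBS ether of the target | O=C1O[C@H]2[C@H](OC(=O)CC(C)C)[C@](O)(C(=O)/C=C/C)[C@@H](C)[C@H](O[Si](C)(C)C(C)(C)C)C[C@H]2C1=C | intermediate
39 | (3aS,5R,6S,7S,8S,8aR)-7-[(2E)-but-2-enoyl]-5,7-dihydroxy-6-methyl-3-methylidene-2-oxooctahydro-2H-cyclohepta[b]furan-8-yl 3-methylbutanoate | C=C1C(=O)O[C@@H]2[C@H]1C[C@@H](O)[C@H](C)[C@@](O)(C(=O)/C=C/C)[C@H]2OC(=O)CC(C)C | target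

**Step count**
Total steps: 27. Longest linear sequence: 27 steps, from but-3-yn-1-ol 1.

**Steps most likely to fail**

Step 17. The ketene may add with poor facial or regiochemical discrimination, or ZnCl2 may strip the acetonide or the triethylsilyl group before the slow cycloaddition is complete. The fallback sets out from 21 and comes back at 27. Hydroxyl-directed epoxidation of 21 with VO(acac)2 and t-BuOOH should give the syn 6β,7β-epoxy alcohol F1. Silylation with Et3SiOTf gives its triethylsilyl ether F2. Dilithioacetate (LiCH2CO2Li from acetic acid and LiN(i-Pr)2) opens the epoxide from the α face at C7, the carbon remote from the C5 oxygen, to the trans hydroxy acid F3. Mitsunobu lactonisation (PPh3, diisopropyl azodicarboxylate) closes the ring with inversion at C6 and gives lactone 27.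

Step 15. The two faces of the aldehyde may be poorly differentiated during ring closure, so that the 5α-alcohol forms beside or instead of 21. The fallback sets out from 20 and comes back at 21. The closure is run as before and the 5α-epimer F4, or the mixture, is oxidised with Dess–Martin periodinane to the cyclohept-6-en-5-one F5. Corey–Bakshi–Shibata reduction with catecholborane and (R)-1-methyl-3,3-diphenyltetrahydro-1H,3H-pyrrolo[1,2-c][1,3,2]oxazaborole, the quaternary C1 acting as the large group, should deliver hydride from the α face and give 21.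

Step 25. The α-hydroxy aldehyde may undergo an α-ketol shift or decompose under the Lewis-acidic chromium salts before the sluggish alkenyl bromide couples. The fallback sets out from 35 and comes back at 38. Barbier allylation with allyl bromide and indium powder in THF/H2O, which attacks only the aldehyde, gives the homoallylic alcohol F6. Dess–Martin oxidation gives the β,γ-unsaturated ketone F7. Et3N-catalysed migration of the double bond into conjugation gives the (E)-enone 38.

**Further compounds**
F1 | step 17 | syn 6β,7β-epoxy-5β-alcohol from 21 | C1[C@@H]2O[C@@H]2[C@H](O)[C@]3(COC(C)(C)O3)[C@@H](C)[C@@H]1O[Si](C)(C)C(C)(C)C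
F2 | step 17 | 5β-triethylsilyl ether of F1 | C1[C@@H]2O[C@@H]2[C@H](O[Si](CC)(CC)CC)[C@]3(COC(C)(C)O3)[C@@H](C)[C@@H]1O[Si](C)(C)C(C)(C)C
F3 | step 17 | trans hydroxy acid (6β-OH, 7α-CH2CO2H) | C1[C@@H](CC(=O)O)[C@H](O)[C@H](O[Si](CC)(CC)CC)[C@]2(COC(C)(C)O2)[C@@H](C)[C@@H]1O[Si](C)(C)C(C)(C)C
F4 | step 15 | 5α-epimer of 21 | C1C=C[C@@H](O)[C@]2(COC(C)(C)O2)[C@@H](C)[C@@H]1O[Si](C)(C)C(C)(C)C
F5 | step 15 | cyclohept-6-en-5-one with C1/C2 acetonide, 10α-methyl, 9β-OTBS | C1C=CC(=O)[C@]2(COC(C)(C)O2)[C@@H](C)[C@@H]1O[Si](C)(C)C(C)(C)C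
F6 | step 25 | C2 homoallylic alcohol, allyl adduct of 35 (C2 epimers) | O=C1O[C@H]2[C@H](OC(=O)CC(C)C)[C@](O)(C(O)CC=C)[C@@H](C)[C@H](O[Si](C)(C)C(C)(C)C)C[C@H]2C1=C
F7 | step 25 | β,γ-unsaturated ketone (but-3-enoyl on C1) | O=C1O[C@H]2[C@H](OC(=O)CC(C)C)[C@](O)(C(=O)CC=C)[C@@H](C)[C@H](O[Si](C)(C)C(C)(C)C)C[C@H]2C1=C
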